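**Plan**
- Cuts: first the two O–Si bonds. Then one retro-oxa-[4+2] cuts O1–C2 and C3–C4 of ring C, giving a styryl-substituted o-quinone methide (ring A, C4, styryl arm) and an (E)-1,3-diarylpropene (ring B, C2, C3, benzyl arm).
- Enabling feature: O1–C8a–C4a–C4 is an o-hydroxybenzyl unit whose C4 is also allylic to the styryl group, so a C4 carbinol ionises easily to a planar methide. C2=C3 of the partner is polarised by the 2,4-dimethoxyphenyl ring B (C3 nucleophilic, C2 cation-stabilising).
- Further cuts: the methide precursor goes back to a 2'-hydroxychalcone (aldol C=C). The diarylpropene is cut at the CH2–aryl bond (allyl–aryl coupling) and at the carbinol–vinyl bond.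
- Forward: fragment 1 by condensation, monosilylation and 1,2-reduction (steps 1–3); fragment 2 by vinyl addition and palladium coupling (steps 4–5). Ring C, the only ring made, closes in step 6, and desilylation ends the route (step 7).
- Stereochemistry: the racemic carbinol centre is erased and both enantiomers converge on one methide. A chiral Brønsted acid bound to the methide oxygen sets C4, and the (E)-alkene gives C2/C3 trans. The (E)-methide and the ring B endo approach give C3/C4 trans and C2/C4 cis (all-equatorial).

Key step: step 6

Assumption: the (R)-configured catalyst is taken to leave open the Si face of the methide carbon C4, which leads to (2R,3R,4R); if the sense of induction is the opposite, the (S)-catalyst is used and nothing else changes.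

Step 1
Reactants: 1 2'-hydroxy-4'-methoxyacetophenone (paeonol); 2 4-hydroxybenzaldehyde
Product: 3 (E)-1-(2-hydroxy-4-methoxyphenyl)-3-(4-hydroxyphenyl)prop-2-en-1-one
Conditions: KOH (50% aq), EtOH, rt; then aq HCl to pH 5
Reagents that add atoms: none
Why: Claisen–Schmidt aldol condensation, in which the enolate of 1 adds to 2 and E1cB loss of water gives the conjugated (E)-enone, a transformation well known for 2'-hydroxychalcones.

Step 2
Reactants: 3 (E)-1-(2-hydroxy-4-methoxyphenyl)-3-(4-hydroxyphenyl)prop-2-en-1-one
Product: 4 (E)-3-[4-(tert-butyldimethylsilyloxy)phenyl]-1-(2-hydroxy-4-methoxyphenyl)prop-2-en-1-one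
Conditions: TBSCl (1.05 equiv), imidazole, DMF, 0 °C
Reagents that add atoms: tert-butyldimethylsilyl chloride (TBSCl), CC(C)(C)[Si](C)(C)Cl
Why: Chemoselective phenol silylation, since the 2'-OH is tied up in a strong hydrogen bond to the ketone and one equivalent of TBSCl goes to the free 4-OH; this silyl ether is the helper that later blocks the p-quinone methide tautomer.

Step 3
Reactants: 4 (E)-3-[4-(tert-butyldimethylsilyloxy)phenyl]-1-(2-hydroxy-4-methoxyphenyl)prop-2-en-1-one
Product: 5 rac-2-[(E)-3-[4-(tert-butyldimethylsilyloxy)phenyl]-1-hydroxyprop-2-enyl]-5-methoxyphenol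
Conditions: i-Bu2AlH (2.5 equiv), CH2Cl2, −78 °C; then aq potassium sodium tartrate; crude product used directly
Reagents that add atoms: none
Why: 1,2-Reduction of an enone with an aluminium hydride, in which the first equivalent forms the aluminium phenoxide and the second delivers hydride to the chelated C=O; the carbinol centre is racemic on purpose because step 6 erases it.

Step 4
Reactants: 6 2,4-dimethoxybenzaldehyde; 7 vinylmagnesium bromide
Product: 8 rac-1-(2,4-dimethoxyphenyl)prop-2-en-1-ol
Conditions: THF, 0 °C; then sat. aq NH4Cl
Reagents that add atoms: none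
Why: Grignard 1,2-addition to an aromatic aldehyde; the carbinol centre is racemic and is erased in step 5.

Step 5
Reactants: 8 rac-1-(2,4-dimethoxyphenyl)prop-2-en-1-ol; 9 4-(tert-butyldimethylsilyloxy)phenylboronic acid
Product: 10 (E)-1-(2,4-dimethoxyphenyl)-3-[4-(tert-butyldimethylsilyloxy)phenyl]prop-1-ene
Conditions: Pd(PPh3)4 (5 mol %), 1,4-dioxane, 80 °C
Reagents that add atoms: none
Why: Palladium-catalysed allyl–aryl coupling of a free allylic alcohol (Tsuji–Trost ionisation joined to Suzuki–Miyaura transmetalation), in which the boronic acid activates the hydroxyl group, zerovalent palladium forms the syn-1-aryl-π-allyl complex, and reductive elimination at the unsubstituted terminus gives the linear (E)-styrene.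

Step 6
Reactants: 5 rac-2-[(E)-3-[4-(tert-butyldimethylsilyloxy)phenyl]-1-hydroxyprop-2-enyl]-5-methoxyphenol; 10 (E)-1-(2,4-dimethoxyphenyl)-3-[4-(tert-butyldimethylsilyloxy)phenyl]prop-1-ene
Product: 12 (2R,3R,4R)-3-[4-(tert-butyldimethylsilyloxy)benzyl]-4-[(E)-4-(tert-butyldimethylsilyloxy)styryl]-2-(2,4-dimethoxyphenyl)-7-methoxychroman, via (E)-o-quinone methide 11 (not isolated)
Conditions: (R)-3,3'-bis(2,4,6-triisopropylphenyl)-1,1'-binaphthalene-2,2'-diyl N-(trifluoromethylsulfonyl)phosphoramide (10 mol %), 5 Å molecular sieves, toluene, −30 °C, slow addition of 5 to 10 (2 equiv)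
Reagents that add atoms: none
Why: Proposed new method: the acid ionises both enantiomers of 5 to one and the same planar, hydrogen-bonded (E)-o-quinone methide 11 (stereoablative, hence stereoconvergent), whose O=C8a–C4a=C4 heterodiene takes up the C2=C3 bond of 10 in a strongly asynchronous inverse-electron-demand oxa-Diels–Alder reaction in which C3–C4 forms ahead of O1–C2. The closest known reaction types are the chiral phosphoric acid catalysed [4+2] cycloadditions of in situ formed o-quinone methides with o-hydroxystyrenes or 2-vinylindoles and the contact-ion-pair allylic substitutions of 2-(hydroxyallyl)phenols under chiral N-triflylphosphoramide catalysis; not yet shown is the pairing of a styryl-substituted methide with a styrene that offers the catalyst no hydrogen-bond donor, which is why the more acidic, single-point-binding phosphoramide is chosen. Ring C is the only ring closed, by intermolecular [4+2] annulation, which in the stepwise limit is a 6-exo-trig capture of the 2,4-dimethoxybenzyl cation at C2 by the ring A oxygen. C4 is controlled by the catalyst, whose 3,3'-aryl groups leave one face of the bound methide open; C2/C3 trans is carried over suprafacially from the (E)-geometry of 10; C3/C4 trans and C2/C4 cis follow from the (E)-methide geometry and the ring B endo approach, and as this is also the all-equatorial isomer a stepwise collapse should end at the same relative configuration. The step needs attack at C4 and not at the far styryl carbon, cross- and not self-reaction, and no loss of the methide by closure onto its own styryl arm: the silyl ether shuts off the p-quinone methide tautomer so that the catalyst sits on the oxygen next to C4 and only attack at C4 can end in a six-membered ring, the two methoxy groups make C3 of 10 the best nucleophile present, the (E)-methide cannot reach its own styryl terminus, and slow addition of 5 to excess 10 keeps the methide dilute.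

Step 7
Reactants: 12 (2R,3R,4R)-3-[4-(tert-butyldimethylsilyloxy)benzyl]-4-[(E)-4-(tert-butyldimethylsilyloxy)styryl]-2-(2,4-dimethoxyphenyl)-7-methoxychroman
Product: 13 caraganin C, (2R,3R,4R)-2-(2,4-dimethoxyphenyl)-3-(4-hydroxybenzyl)-4-[(E)-4-hydroxystyryl]-7-methoxychroman
Conditions: n-Bu4NF (2.5 equiv), AcOH (2.5 equiv), THF, 0 °C
Reagents that add atoms: none
Why: Fluoride-induced cleavage of both aryl silyl ethers, buffered with acetic acid so that no phenoxide persists; no bond at C2, C3 or C4 is touched, so the three stereocentres are kept.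

**Compound list**
1 | 2'-hydroxy-4'-methoxyacetophenone (paeonol) | CC(=O)c1ccc(OC)cc1O | starting material
2 | 4-hydroxybenzaldehyde | O=Cc1ccc(O)cc1 | starting material
3 | (E)-1-(2-hydroxy-4-methoxyphenyl)-3-(4-hydroxyphenyl)prop-2-en-1-one | COc1ccc(C(=O)/C=C/c2ccc(O)cc2)c(O)c1 | intermediate
4 | (E)-3-[4-(tert-butyldimethylsilyloxy)phenyl]-1-(2-hydroxy-4-methoxyphenyl)prop-2-en-1-one | COc1ccc(C(=O)/C=C/c2ccc(O[Si](C)(C)C(C)(C)C)cc2)c(O)c1 | intermediate
5 | rac-2-[(E)-3-[4-(tert-butyldimethylsilyloxy)phenyl]-1-hydroxyprop-2-enyl]-5-methoxyphenol (racemic carbinol centre) | COc1ccc(C(O)/C=C/c2ccc(O[Si](C)(C)C(C)(C)C)cc2)c(O)c1 | intermediate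
6 | 2,4-dimethoxybenzaldehyde | COc1ccc(C=O)c(OC)c1 | starting material
7 | vinylmagnesium bromide | C=C[Mg]Br | starting material
8 | rac-1-(2,4-dimethoxyphenyl)prop-2-en-1-ol (racemic carbinol centre) | C=CC(O)c1ccc(OC)cc1OC | intermediate
9 | 4-(tert-butyldimethylsilyloxy)phenylboronic acid | CC(C)(C)[Si](C)(C)Oc1ccc(B(O)O)cc1 | starting material
10 | (E)-1-(2,4-dimethoxyphenyl)-3-[4-(tert-butyldimethylsilyloxy)phenyl]prop-1-ene | COc1ccc(/C=C/Cc2ccc(O[Si](C)(C)C(C)(C)C)cc2)c(OC)c1 | intermediate
11 | (6E)-6-[(E)-3-[4-(tert-butyldimethylsilyloxy)phenyl]prop-2-enylidene]-3-methoxycyclohexa-2,4-dien-1-one (o-quinone methide, not isolated) | COC1=CC(=O)/C(=C/C=C/c2ccc(O[Si](C)(C)C(C)(C)C)cc2)C=C1 | intermediate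
12 | (2R,3R,4R)-3-[4-(tert-butyldimethylsilyloxy)benzyl]-4-[(E)-4-(tert-butyldimethylsilyloxy)styryl]-2-(2,4-dimethoxyphenyl)-7-methoxychroman | COc1ccc2c(c1)O[C@@H](c1ccc(OC)cc1OC)[C@H](Cc1ccc(O[Si](C)(C)C(C)(C)C)cc1)[C@H]2/C=C/c1ccc(O[Si](C)(C)C(C)(C)C)cc1 | intermediate
13 | caraganin C | COc1ccc2c(c1)O[C@@H](c1ccc(OC)cc1OC)[C@H](Cc1ccc(O)cc1)[C@H]2/C=C/c1ccc(O)cc1 | target

**Step count**
Total step count: 7. Longest linear sequence: 5 steps (1, 2, 3, 6, 7).

**Steps most likely to fail**

Step 6 (proposed method).
- What may go wrong: facial discrimination may be poor, because the alkene partner gives the catalyst no second binding point.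
- The methide may also be lost in four ways: closure onto its own styryl arm, hydride transfer between two methide-derived species, attack at the far styryl carbon, or Friedel–Crafts capture through ring B.
- Fallback (known chemistry; sets out from 4, uses 5, comes back at 12): the alkene partner is given a temporary ortho-hydroxyl group. The step then becomes the established bifunctional chiral phosphoric acid catalysed [4+2] cycloaddition of o-quinone methides with o-hydroxystyrenes, and both halves come from the same chalcone.
- Hydrogenation of 4 (H2, Pd/C, EtOAc) should give the dihydrochalcone F1. NaBH4 (THF/EtOH) should give the saturated o-hydroxybenzyl alcohol F2. Acid-catalysed loss of water (pyridinium p-toluenesulfonate, toluene, 60 °C) should give the (E)-o-hydroxystyrene F3.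
- 5 and F3 with (R)-3,3'-bis(2,4,6-triisopropylphenyl)-1,1'-binaphthalene-2,2'-diyl hydrogen phosphate (molecular sieves, toluene) should give the 2'-hydroxy cycloadduct F4. Its only free phenol is then methylated (MeI, K2CO3, dry acetone) to 12.

Step 3.
- What may go wrong: hydride may be delivered in a conjugate sense instead of to the carbonyl. The aluminium alkoxide may ionise and take up a second hydride (over-reduction). The very labile doubly activated carbinol may ionise during work-up.
- Fallback (sets out from 2, comes back at 5): the carbinol carbon is made by C–C bond formation instead of reduction.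
- Silylation of 2 (TBSCl, imidazole, DMF) should give 4-(tert-butyldimethylsilyloxy)benzaldehyde F5. A Wittig reaction with (triphenylphosphoranylidene)acetaldehyde (toluene, 80 °C) should give the (E)-cinnamaldehyde F6.
- Commercial 2-bromo-5-methoxyphenol is turned with n-BuLi (2.1 equiv, THF, −78 °C) into the dilithio species F7. This should add 1,2 to F6 and give 5 after a quench with aq NH4Cl.

Step 5.
- What may go wrong: ionisation of the free alcohol may be slow and protodeboronation may compete. The electron-rich carbinol may undergo acid-type self-condensation. The double bond may migrate through a palladium hydride.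
- Fallback (sets out from 6, comes back at 10): the alkene is made by addition and dehydration, so its position is fixed by the carbon skeleton.
- Commercial 4-(2-bromoethyl)phenol is silylated (TBSCl, imidazole) to the bromide F8. F8 is converted with Mg (THF) into the Grignard reagent F9, which is added to 6 to give the saturated benzylic alcohol F10.
- Catalytic pyridinium p-toluenesulfonate (toluene, 60 °C, molecular sieves) should remove water by an E1 path through the 2,4-dimethoxybenzyl cation. This cation can lose a proton only from the one neighbouring CH2, so it gives (E)-configured 10.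

**Further compounds**
F1 | step 6 | 3-[4-(tert-butyldimethylsilyloxy)phenyl]-1-(2-hydroxy-4-methoxyphenyl)propan-1-one | COc1ccc(C(=O)CCc2ccc(O[Si](C)(C)C(C)(C)C)cc2)c(O)c1
F2 | step 6 | rac-2-[3-[4-(tert-butyldimethylsilyloxy)phenyl]-1-hydroxypropyl]-5-methoxyphenol | COc1ccc(C(O)CCc2ccc(O[Si](C)(C)C(C)(C)C)cc2)c(O)c1
F3 | step 6 | (E)-2-[3-[4-(tert-butyldimethylsilyloxy)phenyl]prop-1-enyl]-5-methoxyphenol | COc1ccc(/C=C/Cc2ccc(O[Si](C)(C)C(C)(C)C)cc2)c(O)c1
F4 | step 6 | (2R,3R,4R)-3-[4-(tert-butyldimethylsilyloxy)benzyl]-4-[(E)-4-(tert-butyldimethylsilyloxy)styryl]-2-(2-hydroxy-4-methoxyphenyl)-7-methoxychroman | COc1ccc2c(c1)O[C@@H](c1ccc(OC)cc1O)[C@H](Cc1ccc(O[Si](C)(C)C(C)(C)C)cc1)[C@H]2/C=C/c1ccc(O[Si](C)(C)C(C)(C)C)cc1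
F5 | step 3 | 4-(tert-butyldimethylsilyloxy)benzaldehyde | O=Cc1ccc(O[Si](C)(C)C(C)(C)C)cc1
F6 | step 3 | (E)-3-[4-(tert-butyldimethylsilyloxy)phenyl]prop-2-enal | O=C/C=C/c1ccc(O[Si](C)(C)C(C)(C)C)cc1
F7 | step 3 | lithium 2-lithio-5-methoxyphenolate | [Li]c1ccc(OC)cc1O[Li]
F8 | step 5 | [4-(2-bromoethyl)phenoxy](tert-butyl)dimethylsilane | BrCCc1ccc(O[Si](C)(C)C(C)(C)C)cc1
F9 | step 5 | 2-[4-(tert-butyldimethylsilyloxy)phenyl]ethylmagnesium bromide | Br[Mg]CCc1ccc(O[Si](C)(C)C(C)(C)C)cc1
F10 | step 5 | rac-3-[4-(tert-butyldimethylsilyloxy)phenyl]-1-(2,4-dimethoxyphenyl)propan-1-ol | COc1ccc(C(O)CCc2ccc(O[Si](C)(C)C(C)(C)C)cc2)c(OC)c1
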